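Reckon 0.833 first for the flask, the chair opened: the substrate charge over the reagent charge, called here the load. The earlier runs and the flask stand below.

| setting | winter | dawn | flask |
|---|---|---|---|
| substrate | 0.10 M | 0.15 M | 0.20 M |
| reagent in the second phase | 0.24 M | 0.24 M | 0.240 M |
| remark | run made earlier | run made earlier |  |
| time |  |  | 6.0 h |
| volume of the second phase over the first |  |  | 1.0 |

- winter (time / h: target / %, substrate / %): 0.0667: 48, 7; 0.333: 9, 0; 1.50: 3, 0; 8.00: 0, 0
- dawn (time / h: target / %, substrate / %): 0.0667: 45, 11; 0.333: 8, 0; 1.50: 3, 5; 8.00: 0, 0

(standard deviation of a reading: 2 percentage points)

- charges count per volume of the first phase; a concentration in a rate is the amount of a species over the volume of its own phase; every rate counts per litre of the first phase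
- the analysis behind the earlier runs scatters by 2 percentage points, standard deviation
- the earlier runs hold the two phases in the same ratio of volumes as the flask asked about
- a reading or a percentage of target counts all its forms, free or not

- time, not beyond 6.0 h, at which the flask holds most target
- the amount of target, in percent of the substrate charged, at that time

The chair noted that the winter run has load 0.417 and the dawn run 0.625. The analyst reported that a pseudo-first-order constant read from the substrate at the first reading falls from 39.9 h⁻¹ in winter to 33.1 h⁻¹ in dawn. A true pseudo-first-order loss keeps one constant, so the analyst thought the load counts.

The chair then drew a line through the target at the first reading of each run, 0.0667 h. It loses 14 percentage points per unit of load. A member objected that the gap between the readings is 3 points against a scatter of 2 points, and that a first reading need not be a peak. The chair accepted both points. The chair still committed to a best near that time, at about 42.0% for the flask.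

The forecast gave 44% at 0.08 h, above the chair's number, and said: “The runs have no points before 4 min, so this is uncertain.” The flask gives 38.8% at 0.0759 h, which is 3.2 points below the chair's number.

    reagent in the reaction phase ⇌ reagent in the second phase, rate k1*([reagent in the reaction phase] - [reagent in the second phase]/K1) per volume of the first phase (partition coefficient = 1.50, kL = 0.00460 s⁻¹)
    substrate + reagent in the reaction phase ⇌ target (K = 230 M⁻¹, k = 1.80 M⁻¹ s⁻¹)
    target ⇌ product in the second phase, rate k3*([target] - [product in the second phase]/K3) per volume of the first phase (partition coefficient = 0.470, kL = 0.00660 s⁻¹)
    target → decomposed product (k = 0.00350 s⁻¹)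
    2 reagent in the reaction phase → homo dimer (k = 0.0260 M⁻¹ s⁻¹)
    substrate ⇌ dormant form (K = 5.30, k = 0.00250 s⁻¹)

Up to 0.0759 h, reagent crossed into the reaction phase and met substrate, which was also entering the dormant form; the flask then held 38.8% target, its second-phase form counted, 28.8% dormant form and c(reagent in the reaction phase) of 0.0132 M, with 45.7% of the reagent's own charge still in the second phase. Reaction-phase target went on to decomposed product, with a half-life of 0.055 h by this step alone, short against 6.0 h, and the flask held 94.4% decomposed product at 6.00 h. The neighbour flask with 0.080 M of substrate has load 0.333; the line gives it 49.2%, and it reached 56.2%.

(All runs are simulated for an exercise; scatter was added.)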